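- In the spring run, which is this very flask followed so far, X has lost more than D has gained: at 10.0 min, X is down by 70.7 % and D stands at 17.9 %. The quantity to watch is therefore what a D costs in Z.

| flask | X | Z | temperature | remark | time |
|---|---|---|---|---|---|
| spring | 20 mM | 22 mM | 25 °C | the very flask that is asked about, followed so far |  |
| summer | 10 mM | 22 mM | 20 °C | run made earlier |  |
| flask | 20 mM | 22.0 mM | 25 °C |  | 12 min |

| run | time / min | D / % | X / % |
|---|---|---|---|
| spring | 1.33 | 7.0 | 52.0 |
| spring | 3.00 | 12.4 | 40.3 |
| spring | 6.00 | 16.7 | 34.8 |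
| spring | 10.0 | 17.9 | 29.3 |
| summer | 0.500 | 0 | 78.9 |
| summer | 1.00 | 3.6 | 63.7 |
| summer | 2.50 | 13.5 | 37.3 |
| summer | 6.00 | 26.3 | 21.4 |

(scatter of a reading: 1 percentage point)

1. D, in percent of the X first charged, at 12 min
2. the remedy with the largest gain of D, or "none" below 2 percentage points (Tuesday's / Thursday's / Wednesday's / Friday's / none)
3. D present, with what was taken out counted in, in percent of the X first charged, after Thursday's
4. D present, with what was taken out counted in, in percent of the X first charged, after Wednesday's

- Tuesday's: at 12 min take out 90 % of the D then present, then wait 12 min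
- Thursday's: at 12 min raise the temperature by 10 K, then wait 12 min
- Wednesday's: change nothing and wait 12 min more
- Friday's: at 12 min add Z, 100 % of the amount charged, then wait 12 min

- what is taken out of D is counted as made
- additions bring no volume worth counting

- Z is not read, so I bill it in points of the X charged. In the summer run D reads 0 % at 0.500 min while X is already falling, so I assume that each X lost takes one Z and that each D takes one more.
- On that bill Z is the limiting reagent, with a charge of 110 % of X against 2 Z per X on the full way to D.
- The yield on Z, D over billed Z and so a mean over the whole curve, is 0.202 in the spring run at 10.0 min.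
- But a mean can hide a drift. The same ratio in the spring run reads 0.172 at 3.00 min and 0.204 at 6.00 min. The scatter moves it by about 0.0113, so I read it as flat over the last two readings.
- For the flask at 12 min, D gained 1.2 percentage points over the last 4.00 min, and that mean slope carried forward gives 18.5 %. But the gain is about as large as its own scatter, 1.4 points, so I claim this to within a point or so.
- Added Z at this yield makes Friday's gain 22 points. The objection is that the bill leaves 21 points of Z unspent while D barely moves, so Z may leak past the bill and w may be too high. The spring charge bought 17.9 % of D by 10.0 min, so I take 18 points as the low end for Friday's.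
- Waiting in the flask should bring D towards w times the charge, 22.2 %. w was read at one temperature, so I put no number on Thursday's.
- The forecast gives 18.5 % (17.5 % to 19.8 %) now, 19.5 % after Thursday's, 19.2 % after Wednesday's and Friday's as best, saying “Fresh Z restarts the second step”.
- The flask gives 19.7 % at 12 min, 22.7 % after Wednesday's and 27.5 % after Thursday's. Friday's gains 22 points, more than any other remedy, against my 22 points.

    Z + Q → D (k = 0.432 M⁻¹ s⁻¹, Ea = 56.0 kJ mol⁻¹)
    Z + L ⇌ J (K = 100 M⁻¹, k = 2.57 M⁻¹ s⁻¹, Ea = 55.0 kJ mol⁻¹, ΔH = −28.0 kJ mol⁻¹)
    D ⇌ E (K = 0.330, k = 0.0316 s⁻¹, Ea = 80.0 kJ mol⁻¹, ΔH = −10.0 kJ mol⁻¹)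
    X + Z ⇌ Q (K = 210 M⁻¹, k = 0.615 M⁻¹ s⁻¹, Ea = 57.0 kJ mol⁻¹, ΔH = −15.0 kJ mol⁻¹)
    Q ⇌ L (K = 3.01, k = 0.00556 s⁻¹, Ea = 93.0 kJ mol⁻¹, ΔH = −15.0 kJ mol⁻¹)
    (constants at 25 °C)

- In the flask at 0.716 min, the step from X + Z to Q uses Z 3.6 times as fast as the step from Z + Q to D, forward rate of the reversible step counted. At 12.0 min, [Z] in the flask stands at 7.9 % of its charge. Carried to the same flask charged with 37 mM of Z, w gives 37.4 % of D at 12 min, and that flask holds 40.6 %.

All runs are simulated from invented constants, noise included.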